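Ring A of the target carries two adjacent oxygens, O1 on C7a and the methoxy oxygen on C7, directly beside the ring fusion. This pattern is read as the ether oxygen of an ynol ether plus the ring oxygen of a furan: one gold-catalysed furan–yne benzannulation forges C3a–C7a and C6–C7, closing the dihydrofuran ring B and the benzene ring A together and delivering the C7 phenol. Its precursor is the (1S,2R) syn ethynyl ether of a 1-aryl-2-furylpropane-1,3-diol whose furan carries a masked formyl group at C4; both stereocentres come from an Evans syn aldol and are untouched by the annulation. Methylation, acetal hydrolysis, Knoevenagel–Doebner chain extension and desilylation finish the synthesis.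

Key step: step 11

Remark on stereochemistry: the target is the (2S,3R) 2,3-trans compound. The annulation leaves both centres untouched and ties O1 and C3a to the same side, so the open-chain ether must be the (1S,2R), 1,2-syn isomer (aldol sense). The 1,2-anti isomer would end as the cis ring.

Remark on protecting groups: both hydroxyls are carried as TIPS ethers, because a primary TBS ether can shift to the neighbouring potassium alkoxide during ynol ether formation. The formyl group is carried as a 1,3-dioxolane, which resists the boron triflate of the aldol and traces of acid better than an open-chain acetal.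

Assumption: compounds 1, 3, 11 and 26, ethyl bromoacetate and all reagents are purchased.

Step 1
Reactants: 1 syringaldehyde (4-hydroxy-3,5-dimethoxybenzaldehyde)
Product: 2 3,5-dimethoxy-4-(triisopropylsilyloxy)benzaldehyde
Conditions: TIPSCl, imidazole, DMAP (cat.), DMF, rt
Reagents that add atoms: triisopropylsilyl chloride, CC(C)[Si](Cl)(C(C)C)C(C)C
Why: Silylation of the phenol (nucleophilic substitution at silicon via the N-silylimidazolium ion) should proceed cleanly, and the bulky TIPS ether is chosen because it must survive boron triflate, hydride, potassium hydride and butyllithium before fluoride removes it at the end.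

Step 2
Reactants: 3 3-furaldehyde (furan-3-carbaldehyde)
Product: 7 5-bromofuran-3-carbaldehyde, via lithium α-morpholino alkoxide 4 (not isolated), via C5-lithiated alkoxide 5 (not isolated), via C5-brominated alkoxide 6 (not isolated)
Conditions: morpholine, n-BuLi, THF, −78 °C; then 3; sec-BuLi, −78 °C; BrCl2CCCl2Br, −78 °C → rt; H2O work-up
Reagents that add atoms: 1,2-dibromo-1,1,2,2-tetrachloroethane, ClC(Cl)(Br)C(Cl)(Cl)Br
Why: Directed metalation with in situ protection of the aldehyde: lithium morpholide adds to the formyl group to give an α-amino alkoxide that masks the carbonyl and screens C2, so sec-BuLi should remove the remaining α-proton at C5, the aryllithium is brominated by halogen transfer and the hemiaminal collapses to the aldehyde on aqueous work-up.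

Step 3
Reactants: 7 5-bromofuran-3-carbaldehyde
Product: 8 2-(5-bromofuran-3-yl)-1,3-dioxolane
Conditions: ethylene glycol, PPTS (cat.), toluene, reflux (Dean–Stark)
Reagents that add atoms: ethylene glycol, OCCO
Why: Acid-catalysed acetalisation driven by azeotropic removal of water converts the formyl group into a dioxolane that is inert to the zinc enolate, hydride, potassium hydride and butyllithium used later.

Step 4
Reactants: 8 2-(5-bromofuran-3-yl)-1,3-dioxolane
Product: 9 ethyl 2-[4-(1,3-dioxolan-2-yl)furan-2-yl]acetate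
Conditions: BrZnCH2CO2Et (from ethyl bromoacetate, Zn dust, TMSCl cat., THF), Pd2(dba)3 (1 mol %), XPhos (4 mol %), THF, 50 °C
Reagents that add atoms: (2-ethoxy-2-oxoethyl)zinc bromide, CCOC(=O)C[Zn]Br
Why: Negishi cross-coupling of a Reformatsky zinc enolate (palladium-catalysed α-arylation of an acetate under near-neutral conditions) should replace the reactive bromide of the 2-bromofuran by the CH2CO2Et unit without touching the acetal.

Step 5
Reactants: 9 ethyl 2-[4-(1,3-dioxolan-2-yl)furan-2-yl]acetate
Product: 10 2-[4-(1,3-dioxolan-2-yl)furan-2-yl]acetic acid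
Conditions: LiOH·H2O, THF/H2O (3:1), 0 °C → rt; then 0.5 M HCl to pH 4 at 0 °C
Reagents that add atoms: lithium hydroxide (its oxygen becomes the acid OH), [Li+].[OH-]
Why: Saponification of the ethyl ester by acyl–oxygen cleavage is followed by a cold, brief acidification to pH 4 that liberates the acid while the dioxolane stays intact.

Step 6
Reactants: 10 2-[4-(1,3-dioxolan-2-yl)furan-2-yl]acetic acid; 11 (S)-4-benzyloxazolidin-2-one
Product: 13 (S)-4-benzyl-3-{2-[4-(1,3-dioxolan-2-yl)furan-2-yl]acetyl}oxazolidin-2-one, via mixed pivalic anhydride 12 (not isolated)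
Conditions: PivCl, Et3N, THF, −20 °C; then 11, LiCl, −20 °C → rt
Reagents that add atoms: none
Why: N-Acylation of the oxazolidinone through a mixed pivalic anhydride, with LiCl raising the acidity of the oxazolidinone N–H so that triethylamine suffices, should attack the less hindered furylacetyl carbonyl selectively; the stereocentre of the auxiliary is not involved.

Step 7
Reactants: 13 (S)-4-benzyl-3-{2-[4-(1,3-dioxolan-2-yl)furan-2-yl]acetyl}oxazolidin-2-one; 2 3,5-dimethoxy-4-(triisopropylsilyloxy)benzaldehyde
Product: 15 (S)-4-benzyl-3-{(2R,3S)-3-[3,5-dimethoxy-4-(triisopropylsilyloxy)phenyl]-2-[4-(1,3-dioxolan-2-yl)furan-2-yl]-3-hydroxypropanoyl}oxazolidin-2-one, via Z-dibutylboron enolate 14 (not isolated)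
Conditions: Bu2BOTf, i-Pr2NEt, CH2Cl2, −78 → 0 °C; then 2, −78 → 0 °C; pH 7 buffer/MeOH
Reagents that add atoms: none
Why: Evans syn aldol reaction: soft enolisation gives the Z boron enolate, which reacts through a closed chair (Zimmerman–Traxler) transition state with the imide carbonyls opposed and the aldehyde approaching the enolate face away from the benzyl group, setting C2 (R) and C3 (S) of the acyl chain together as the syn pair.

Step 8
Reactants: 15 the syn aldol adduct
Product: 16 (1S,2R)-1-[3,5-dimethoxy-4-(triisopropylsilyloxy)phenyl]-2-[4-(1,3-dioxolan-2-yl)furan-2-yl]propane-1,3-diol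
Conditions: LiBH4, H2O (1 equiv), Et2O/THF, 0 °C
Reagents that add atoms: none
Why: Reductive cleavage of the N-acyloxazolidinone: borohydride attacks the exocyclic imide carbonyl and reduces the released aldehyde to the primary alcohol at 0 °C, conditions mild enough to avoid retro-aldol cleavage or epimerisation, and the auxiliary is recovered.

Step 9
Reactants: 16 the 1,3-diol
Product: 17 (1S,2R)-1-[3,5-dimethoxy-4-(triisopropylsilyloxy)phenyl]-2-[4-(1,3-dioxolan-2-yl)furan-2-yl]-3-(triisopropylsilyloxy)propan-1-ol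
Conditions: TIPSCl, imidazole, CH2Cl2, 0 °C → rt
Reagents that add atoms: triisopropylsilyl chloride, CC(C)[Si](Cl)(C(C)C)C(C)C
Why: Chemoselective silylation on steric grounds: TIPSCl reacts with the primary hydroxyl far faster than with the hindered secondary benzylic one, and TIPS is used because it does not undergo 1,5 oxygen-to-oxygen migration to the alkoxide in the next step.

Step 10
Reactants: 17 the secondary alcohol
Product: 20 2-{5-[(1S,2R)-1-[3,5-dimethoxy-4-(triisopropylsilyloxy)phenyl]-1-(ethynyloxy)-3-(triisopropylsilyloxy)propan-2-yl]furan-3-yl}-1,3-dioxolane (the syn ethynyl ether), via E-1,2-dichlorovinyl ether 18 (not isolated), via lithium alkoxyacetylide 19 (not isolated)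
Conditions: KH, THF, 0 °C; Cl2C=CHCl, −50 °C → rt; then n-BuLi, −78 → −40 °C; MeOH, −78 °C; cold work-up, used at once
Reagents that add atoms: trichloroethylene, ClC=C(Cl)Cl
Why: Ynol ether synthesis through a dichlorovinyl ether: the potassium alkoxide adds anti to dichloroacetylene generated in situ from trichloroethylene, n-BuLi then effects dehydrochlorination and chlorine–lithium exchange to the lithium alkoxyacetylide, and cold methanol protonates it; the C–O bond at C1 is never broken, so both stereocentres are retained.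

Step 11
Reactants: 20 the syn ethynyl ether
Product: 23 (2S,3R)-2-[3,5-dimethoxy-4-(triisopropylsilyloxy)phenyl]-5-(1,3-dioxolan-2-yl)-3-[(triisopropylsilyloxy)methyl]-2,3-dihydro-1-benzofuran-7-ol, via oxepine 21 (not isolated), via arene oxide 22 (not isolated)
Conditions: Ph3PAuNTf2 (3 mol %), dry CH2Cl2 (0.02 M), 4 Å MS, 0 °C → rt
Reagents that add atoms: none
Why: Monovalent gold binds the ynol ether and polarises it towards a ketene-oxonium form, so furan C2 adds to the oxygen-bearing alkyne carbon and gives a cyclopropyl gold carbenoid; the furan then opens to an aldehyde-terminated vinyl gold carbenoid, the aldehyde oxygen closes onto the carbenoid carbon with release of the catalyst to give oxepine 21, and its valence tautomer, arene oxide 22, opens and tautomerises to the phenol. The closest known reaction type is the gold-catalysed furan–yne phenol synthesis in its heteroatom-substituted-alkyne variant, in which alkynyl ether tethers furnish 7-hydroxy-2,3-dihydrobenzofurans. Ring B closes in a 5-exo-dig mode (C3a–C7a), and ring A closes by disrotatory 6π electrocyclisation of the oxepine (C6–C7). No stereocentre is created in the product: the epoxide carbons of 22 end as sp2 carbons, and C2 and C3, set in the aldol step, lie outside the reacting π system and should be carried through unchanged. The step needs regiocontrol twice, in the first C–C bond formation and in the oxide opening, and both follow from the oxygen on the alkyne: it directs the furan to the alkyne carbon it sits on, and as O1 on C7a it stabilises the cation formed when the C6–O bond of the oxide breaks, so the hydroxyl stays on C7. Chemoselectivity against hydration or phenol addition to the ynol ether is secured by the much faster intramolecular furan attack under dry, dilute conditions.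

Step 12
Reactants: 23 the C7 phenol
Product: 24 (2S,3R)-2-[3,5-dimethoxy-4-(triisopropylsilyloxy)phenyl]-5-(1,3-dioxolan-2-yl)-7-methoxy-3-[(triisopropylsilyloxy)methyl]-2,3-dihydro-1-benzofuran
Conditions: MeI, K2CO3, dry acetone, rt
Reagents that add atoms: iodomethane, CI
Why: Williamson ether synthesis: the C7 phenol is the only acidic hydroxyl and its potassium phenoxide should be methylated by iodomethane while both silyl ethers and the acetal stay in place under anhydrous carbonate.

Step 13
Reactants: 24 the C7 methyl ether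
Product: 25 (2S,3R)-2-[3,5-dimethoxy-4-(triisopropylsilyloxy)phenyl]-7-methoxy-3-[(triisopropylsilyloxy)methyl]-2,3-dihydro-1-benzofuran-5-carbaldehyde
Conditions: 1 M HCl (aq.), THF, 0 °C → rt
Reagents that add atoms: water, O
Why: Acid-catalysed acetal hydrolysis should release the aryl aldehyde at room temperature well before the hindered TIPS ethers or the benzylic ether of ring B are affected.

Step 14
Reactants: 25 the C5 aldehyde; 26 malonic acid
Product: 28 (E)-3-{(2S,3R)-2-[3,5-dimethoxy-4-(triisopropylsilyloxy)phenyl]-7-methoxy-3-[(triisopropylsilyloxy)methyl]-2,3-dihydro-1-benzofuran-5-yl}prop-2-enoic acid, via arylidenemalonic acid 27 (not isolated)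
Conditions: pyridine, piperidine (cat.), 80 °C
Reagents that add atoms: none
Why: Knoevenagel–Doebner condensation: piperidine-mediated condensation with malonic acid gives the arylidenemalonic acid, which loses carbon dioxide in hot pyridine to the thermodynamically favoured E cinnamic acid; the stereocentres are remote from the reacting aldehyde.

Step 15
Reactants: 28 the bis-silylated cinnamic acid
Product: 29 (E)-3-[(2S,3R)-2-(4-hydroxy-3,5-dimethoxyphenyl)-3-(hydroxymethyl)-7-methoxy-2,3-dihydro-1-benzofuran-5-yl]prop-2-enoic acid (CNP0224723.1)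
Conditions: TBAF, AcOH, THF, 0 °C → rt; pH 3 buffer work-up
Reagents that add atoms: none
Why: Fluoride-induced desilylation, driven by the strong Si–F bond, should cleave the aryl and the primary TIPS ether together, and buffering with acetic acid keeps the freed para-hydroxybenzylic ether of ring B from base-induced opening, so that C2 and C3 are preserved.

Compound list

1 | syringaldehyde (4-hydroxy-3,5-dimethoxybenzaldehyde) | COc1cc(C=O)cc(OC)c1O | starting material
2 | 3,5-dimethoxy-4-(triisopropylsilyloxy)benzaldehyde | COc1cc(C=O)cc(OC)c1O[Si](C(C)C)(C(C)C)C(C)C | intermediate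
3 | 3-furaldehyde (furan-3-carbaldehyde) | O=Cc1ccoc1 | starting material
4 | lithium (furan-3-yl)(morpholin-4-yl)methoxide (aminal carbon racemic) | [Li]OC(N1CCOCC1)c1ccoc1 | intermediate (not isolated)
5 | lithium (5-lithiofuran-3-yl)(morpholin-4-yl)methoxide | [Li]OC(N1CCOCC1)c1coc([Li])c1 | intermediate (not isolated)
6 | lithium (5-bromofuran-3-yl)(morpholin-4-yl)methoxide | [Li]OC(N1CCOCC1)c1coc(Br)c1 | intermediate (not isolated)
7 | 5-bromofuran-3-carbaldehyde | O=Cc1coc(Br)c1 | intermediate
8 | 2-(5-bromofuran-3-yl)-1,3-dioxolane | Brc1cc(C2OCCO2)co1 | intermediate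
9 | ethyl 2-[4-(1,3-dioxolan-2-yl)furan-2-yl]acetate | CCOC(=O)Cc1cc(C2OCCO2)co1 | intermediate
10 | 2-[4-(1,3-dioxolan-2-yl)furan-2-yl]acetic acid | OC(=O)Cc1cc(C2OCCO2)co1 | intermediate
11 | (S)-4-benzyloxazolidin-2-one | O=C1N[C@@H](Cc2ccccc2)CO1 | starting material
12 | 2-[4-(1,3-dioxolan-2-yl)furan-2-yl]acetic pivalic anhydride | CC(C)(C)C(=O)OC(=O)Cc1cc(C2OCCO2)co1 | intermediate (not isolated)
13 | (S)-4-benzyl-3-{2-[4-(1,3-dioxolan-2-yl)furan-2-yl]acetyl}oxazolidin-2-one | O=C(Cc1cc(C2OCCO2)co1)N1C(=O)OC[C@@H]1Cc1ccccc1 | intermediate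
14 | Z-dibutylboron enolate of 13 (O–B cis to the furyl group) | CCCCB(CCCC)O/C(=C\c1cc(C2OCCO2)co1)N1C(=O)OC[C@@H]1Cc1ccccc1 | intermediate (not isolated)
15 | (S)-4-benzyl-3-{(2R,3S)-3-[3,5-dimethoxy-4-(triisopropylsilyloxy)phenyl]-2-[4-(1,3-dioxolan-2-yl)furan-2-yl]-3-hydroxypropanoyl}oxazolidin-2-one | COc1cc([C@@H](O)[C@@H](C(=O)N2C(=O)OC[C@@H]2Cc3ccccc3)c4cc(C5OCCO5)co4)cc(OC)c1O[Si](C(C)C)(C(C)C)C(C)C | intermediate
16 | (1S,2R)-1-[3,5-dimethoxy-4-(triisopropylsilyloxy)phenyl]-2-[4-(1,3-dioxolan-2-yl)furan-2-yl]propane-1,3-diol | COc1cc([C@@H](O)[C@@H](CO)c2cc(C3OCCO3)co2)cc(OC)c1O[Si](C(C)C)(C(C)C)C(C)C | intermediate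
17 | (1S,2R)-1-[3,5-dimethoxy-4-(triisopropylsilyloxy)phenyl]-2-[4-(1,3-dioxolan-2-yl)furan-2-yl]-3-(triisopropylsilyloxy)propan-1-ol | COc1cc([C@@H](O)[C@@H](CO[Si](C(C)C)(C(C)C)C(C)C)c2cc(C3OCCO3)co2)cc(OC)c1O[Si](C(C)C)(C(C)C)C(C)C | intermediate
18 | (E)-1,2-dichlorovinyl ether of 17, (1S,2R) | COc1cc([C@@H](O/C(Cl)=C\Cl)[C@@H](CO[Si](C(C)C)(C(C)C)C(C)C)c2cc(C3OCCO3)co2)cc(OC)c1O[Si](C(C)C)(C(C)C)C(C)C | intermediate (not isolated)
19 | lithium acetylide of ynol ether 20, (1S,2R) | COc1cc([C@@H](OC#C[Li])[C@@H](CO[Si](C(C)C)(C(C)C)C(C)C)c2cc(C3OCCO3)co2)cc(OC)c1O[Si](C(C)C)(C(C)C)C(C)C | intermediate (not isolated)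
20 | 2-{5-[(1S,2R)-1-[3,5-dimethoxy-4-(triisopropylsilyloxy)phenyl]-1-(ethynyloxy)-3-(triisopropylsilyloxy)propan-2-yl]furan-3-yl}-1,3-dioxolane (syn ethynyl ether, key-step precursor) | COc1cc([C@@H](OC#C)[C@@H](CO[Si](C(C)C)(C(C)C)C(C)C)c2cc(C3OCCO3)co2)cc(OC)c1O[Si](C(C)C)(C(C)C)C(C)C | intermediate
21 | (2S,3R)-2,3-dihydrofuro[2,3-c]oxepine carrying the aryl group on C2, the silyloxymethyl group on C3 and the dioxolane on the carbon that becomes C5 (oxepine oxygen between the future C6 and C7) | COc1cc([C@H]2OC3=COC=C(C4OCCO4)C=C3[C@@H]2CO[Si](C(C)C)(C(C)C)C(C)C)cc(OC)c1O[Si](C(C)C)(C(C)C)C(C)C | intermediate (not isolated)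
22 | arene oxide valence tautomer of 21: 6,7-epoxy-2,3,6,7-tetrahydrobenzofuran, (2S,3R), epoxide face not defined as either face converges on 23 | COc1cc([C@H]2OC3=C(C=C(C4OCCO4)C5OC35)[C@@H]2CO[Si](C(C)C)(C(C)C)C(C)C)cc(OC)c1O[Si](C(C)C)(C(C)C)C(C)C | intermediate (not isolated)
23 | (2S,3R)-2-[3,5-dimethoxy-4-(triisopropylsilyloxy)phenyl]-5-(1,3-dioxolan-2-yl)-3-[(triisopropylsilyloxy)methyl]-2,3-dihydro-1-benzofuran-7-ol (trans, key-step product) | COc1cc([C@H]2Oc3c(O)cc(C4OCCO4)cc3[C@@H]2CO[Si](C(C)C)(C(C)C)C(C)C)cc(OC)c1O[Si](C(C)C)(C(C)C)C(C)C | intermediate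
24 | (2S,3R)-2-[3,5-dimethoxy-4-(triisopropylsilyloxy)phenyl]-5-(1,3-dioxolan-2-yl)-7-methoxy-3-[(triisopropylsilyloxy)methyl]-2,3-dihydro-1-benzofuran | COc1cc([C@H]2Oc3c(OC)cc(C4OCCO4)cc3[C@@H]2CO[Si](C(C)C)(C(C)C)C(C)C)cc(OC)c1O[Si](C(C)C)(C(C)C)C(C)C | intermediate
25 | (2S,3R)-2-[3,5-dimethoxy-4-(triisopropylsilyloxy)phenyl]-7-methoxy-3-[(triisopropylsilyloxy)methyl]-2,3-dihydro-1-benzofuran-5-carbaldehyde | COc1cc([C@H]2Oc3c(OC)cc(C=O)cc3[C@@H]2CO[Si](C(C)C)(C(C)C)C(C)C)cc(OC)c1O[Si](C(C)C)(C(C)C)C(C)C | intermediate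
26 | malonic acid | OC(=O)CC(=O)O | starting material
27 | arylidenemalonic acid from 25, (2S,3R) | COc1cc([C@H]2Oc3c(OC)cc(C=C(C(=O)O)C(=O)O)cc3[C@@H]2CO[Si](C(C)C)(C(C)C)C(C)C)cc(OC)c1O[Si](C(C)C)(C(C)C)C(C)C | intermediate (not isolated)
28 | (E)-3-{(2S,3R)-2-[3,5-dimethoxy-4-(triisopropylsilyloxy)phenyl]-7-methoxy-3-[(triisopropylsilyloxy)methyl]-2,3-dihydro-1-benzofuran-5-yl}prop-2-enoic acid | COc1cc([C@H]2Oc3c(OC)cc(/C=C/C(=O)O)cc3[C@@H]2CO[Si](C(C)C)(C(C)C)C(C)C)cc(OC)c1O[Si](C(C)C)(C(C)C)C(C)C | intermediate
29 | (E)-3-[(2S,3R)-2-(4-hydroxy-3,5-dimethoxyphenyl)-3-(hydroxymethyl)-7-methoxy-2,3-dihydro-1-benzofuran-5-yl]prop-2-enoic acid | COc1cc([C@H]2Oc3c(OC)cc(/C=C/C(=O)O)cc3[C@@H]2CO)cc(OC)c1O | target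

Total step count: 15. Longest linear sequence: 14 steps (3 to 29, steps 2 to 15).

Steps most likely to fail

Step 11. The gold-activated ynol ether sits on a benzylic carbon that carries a para-silyloxy aryl group. Ionisation of that C–O bond would lead to fragmentation or loss of configuration at C2. Sigmatropic rearrangement of the benzylic alkynyl ether, addition of water or of the product phenol to the activated alkyne, and catalyst deactivation could also compete with the furan attack. The fallback gives up the furan as the source of ring A and uses a benzene ring that already carries both oxygens. It sets out from aldehyde 2 and returns at aldehyde 25. Commercial 5-bromovanillin F1 would be acetalised (ethylene glycol, PPTS, toluene, reflux) to 2-bromo-4-(1,3-dioxolan-2-yl)-6-methoxyphenol F2 and protected (MOMCl, i-Pr2NEt) as the methoxymethyl ether F3. Coupling with BrZnCH2CO2Et (Pd2(dba)3, XPhos) would give the arylacetic ester F4, and LiOH would give the arylacetic acid F5. Attachment to 11 (PivCl, Et3N, LiCl) would give the arylacetyl imide F6. The Evans syn aldol of F6 with 2 (Bu2BOTf, i-Pr2NEt) would give the aldol adduct F7, LiBH4 the diol F8, and TIPSCl with imidazole the primary TIPS ether F9. Treatment of F9 with TFA in wet CH2Cl2 (0 °C → rt) should remove the methoxymethyl group and ionise the benzylic alcohol to a cation that the freed phenol traps to the favoured 2,3-trans ring. C3, set by the auxiliary, controls C2 in this closure. The same acid hydrolyses the dioxolane, giving 25.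

Step 10. Under potassium hydride the alkoxide could take a silyl group from an aryl silyl ether, the hindered alkoxide could add incompletely to dichloroacetylene, and the benzylic ynol ether could rearrange or hydrolyse during work-up. The fallback avoids any potassium alkoxide. It sets out from alcohol 17 and returns at ynol ether 20. Formylation (acetic formic anhydride, pyridine, 0 °C) would give the formate ester F10. Dichloromethylenation of the formyl carbonyl (PPh3, CCl4, THF, 60 °C) would give the 2,2-dichlorovinyl ether F11. n-BuLi (−78 → −40 °C) then effects dehydrochlorination and chlorine–lithium exchange to the same acetylide 19, and cold methanol gives 20.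

Step 2. Site selectivity of the metalation could erode (C2 against C5), metalation could be incomplete, and the halogen transfer could over-react. The fallback replaces directed metalation by electrophilic substitution. It sets out from 3 and returns at 7. Pinnick oxidation (NaClO2, NaH2PO4, 2-methyl-2-butene, t-BuOH/H2O) would give 3-furoic acid F12. Bromination (pyridinium tribromide, AcOH, 40 °C) should occur at C5, the α-position not conjugated with the carboxyl group, to give 5-bromo-3-furoic acid F13. BH3·THF would give (5-bromofuran-3-yl)methanol F14, and MnO2 in CH2Cl2 would return aldehyde 7.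

Further compounds

F1 | step 11 | 5-bromovanillin (3-bromo-4-hydroxy-5-methoxybenzaldehyde) | COc1cc(C=O)cc(Br)c1O
F2 | step 11 | 2-bromo-4-(1,3-dioxolan-2-yl)-6-methoxyphenol | COc1cc(C2OCCO2)cc(Br)c1O
F3 | step 11 | 2-[3-bromo-5-methoxy-4-(methoxymethoxy)phenyl]-1,3-dioxolane | COCOc1c(Br)cc(C2OCCO2)cc1OC
F4 | step 11 | ethyl 2-[5-(1,3-dioxolan-2-yl)-3-methoxy-2-(methoxymethoxy)phenyl]acetate | CCOC(=O)Cc1cc(C2OCCO2)cc(OC)c1OCOC
F5 | step 11 | 2-[5-(1,3-dioxolan-2-yl)-3-methoxy-2-(methoxymethoxy)phenyl]acetic acid | OC(=O)Cc1cc(C2OCCO2)cc(OC)c1OCOC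
F6 | step 11 | (S)-4-benzyl-3-{2-[5-(1,3-dioxolan-2-yl)-3-methoxy-2-(methoxymethoxy)phenyl]acetyl}oxazolidin-2-one | O=C(Cc1cc(C2OCCO2)cc(OC)c1OCOC)N1C(=O)OC[C@@H]1Cc1ccccc1
F7 | step 11 | (S)-4-benzyl-3-{(2S,3S)-3-[3,5-dimethoxy-4-(triisopropylsilyloxy)phenyl]-2-[5-(1,3-dioxolan-2-yl)-3-methoxy-2-(methoxymethoxy)phenyl]-3-hydroxypropanoyl}oxazolidin-2-one | COc1cc([C@@H](O)[C@@H](C(=O)N2C(=O)OC[C@@H]2Cc3ccccc3)c4cc(C5OCCO5)cc(OC)c4OCOC)cc(OC)c1O[Si](C(C)C)(C(C)C)C(C)C
F8 | step 11 | (1S,2R)-1-[3,5-dimethoxy-4-(triisopropylsilyloxy)phenyl]-2-[5-(1,3-dioxolan-2-yl)-3-methoxy-2-(methoxymethoxy)phenyl]propane-1,3-diol | COc1cc([C@@H](O)[C@@H](CO)c2cc(C3OCCO3)cc(OC)c2OCOC)cc(OC)c1O[Si](C(C)C)(C(C)C)C(C)C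
F9 | step 11 | (1S,2R)-1-[3,5-dimethoxy-4-(triisopropylsilyloxy)phenyl]-2-[5-(1,3-dioxolan-2-yl)-3-methoxy-2-(methoxymethoxy)phenyl]-3-(triisopropylsilyloxy)propan-1-ol | COc1cc([C@@H](O)[C@@H](CO[Si](C(C)C)(C(C)C)C(C)C)c2cc(C3OCCO3)cc(OC)c2OCOC)cc(OC)c1O[Si](C(C)C)(C(C)C)C(C)C
F10 | step 10 | formate ester of alcohol 17, (1S,2R) | COc1cc([C@@H](OC=O)[C@@H](CO[Si](C(C)C)(C(C)C)C(C)C)c2cc(C3OCCO3)co2)cc(OC)c1O[Si](C(C)C)(C(C)C)C(C)C
F11 | step 10 | 2,2-dichlorovinyl ether of alcohol 17, (1S,2R) | COc1cc([C@@H](OC=C(Cl)Cl)[C@@H](CO[Si](C(C)C)(C(C)C)C(C)C)c2cc(C3OCCO3)co2)cc(OC)c1O[Si](C(C)C)(C(C)C)C(C)C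
F12 | step 2 | 3-furoic acid | OC(=O)c1ccoc1
F13 | step 2 | 5-bromo-3-furoic acid | OC(=O)c1coc(Br)c1
F14 | step 2 | (5-bromofuran-3-yl)methanol | OCc1coc(Br)c1
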